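**Assumption:** ring positions are named with the cyclohepta[b]furan locants of the target (C-2 lactone carbonyl, C-3a, C-4 … C-8, C-8a). Carbinol 20 is used as a mixture of epimers at its carbinol carbon, because that centre is erased in step 10.

## Retrosynthetic overview

1. Target 28 ⇐ desilylation of 27 ⇐ CO2-relay hydration of alkyne 25 ⇐ acylation of trans-diol 23 with (S)-2-methylbutanoic acid.
2. 23 ⇐ enyne lactone 21 by convex-face epoxidation and anti hydrolysis at the tertiary propargylic carbon (sets C-7 and C-8).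
3. 21 ⇐ key C–O bond: transpositive lactonisation of vinyl alkynyl carbinol acid 20 (closes the γ-lactone, sets C-8a).
4. 20 ⇐ cycloheptenone 15 + acetylide of (S)-but-3-yn-2-ol; 15 ⇐ ring-closing metathesis of the syn-aldol of pent-1-en-3-one with aldehyde 9.
5. 9 ⇐ acrylate Ireland–Claisen with chirality transfer from (S)-but-3-en-2-ol. Ring order: cycloheptene first, γ-lactone second.

## Route

Step 1
Reactants: 1 (S)-but-3-en-2-ol; 2 4,4-diethoxybut-1-ene
Product: 3 (2S,3E)-6,6-diethoxyhex-3-en-2-ol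
Conditions: second-generation Hoveyda–Grubbs catalyst (2 mol%), 2 (3 equiv), CH2Cl2, 40 °C
Reagents that add atoms: none
Why: Olefin cross-metathesis of a secondary allylic alcohol with a terminal homoallylic acetal is E-selective (minor Z isomer removed by chromatography) and does not touch the carbinol stereocentre.

Step 2
Reactants: 3 (2S,3E)-6,6-diethoxyhex-3-en-2-ol; 4 prop-2-enoyl chloride
Product: 5 (2S,3E)-6,6-diethoxyhex-3-en-2-yl prop-2-enoate
Conditions: Et3N, DMAP (cat.), CH2Cl2, 0 °C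
Reagents that add atoms: none
Why: O-Acylation with an acid chloride places the three future lactone carbons on the stereogenic allylic oxygen.

Step 3
Reactants: 5 (2S,3E)-6,6-diethoxyhex-3-en-2-yl prop-2-enoate
Product: 8 methyl (3R,4E)-3-(2,2-diethoxyethyl)-2-methylidenehex-4-enoate, via trimethylsilyl ester 6 (not isolated), via carboxylic acid 7 (not isolated)
Conditions: PCy3 (10 mol%), Me3SiCl, DBU, MeCN, 60 °C; then MeOH, Me3SiCHN2, 0 °C
Reagents that add atoms: (trimethylsilyl)diazomethane, C[Si](C)(C)C=[N+]=[N-]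
Why: Phosphine-catalysed Ireland–Claisen rearrangement of an allyl acrylate (PCy3 conjugate addition, silyl ketene acetal, [3,3] shift through a chair with the carbinol methyl equatorial, loss of PCy3) transfers the (S)-carbinol configuration to the new C-3 centre (R, future C-3a) and gives the (E)-propenyl group; the acid is methylated in the same flask.

Step 4
Reactants: 8 methyl (3R,4E)-3-(2,2-diethoxyethyl)-2-methylidenehex-4-enoate
Product: 9 methyl (3R,4E)-2-methylidene-3-(2-oxoethyl)hex-4-enoate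
Conditions: TsOH·H2O (cat.), acetone/H2O, 23 °C
Reagents that add atoms: water, O
Why: Acid-catalysed acetal hydrolysis frees the aldehyde without affecting the non-epimerisable β-stereocentre.

Step 5
Reactants: 9 methyl (3R,4E)-2-methylidene-3-(2-oxoethyl)hex-4-enoate; 10 pent-1-en-3-one
Product: 13 methyl (3R,4E)-3-[(2R,3S)-2-hydroxy-3-methyl-4-oxohex-5-en-1-yl]-2-methylidenehex-4-enoate, via enol borinate 11 (not isolated), via boron aldolate 12 (not isolated)
Conditions: (−)-Ipc2BOTf, iPr2NEt, CH2Cl2, −78 °C; 9, −78 → −20 °C; H2O2, pH 7 buffer, MeOH, 0 °C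
Reagents that add atoms: none
Why: Paterson boron aldol reaction, in which the (Z)-enol diisopinocampheylborinate adds through a chair Zimmerman–Traxler transition state to the si face of the aldehyde, sets the syn hydroxy/methyl pair (future C-5 R, C-6 S) under reagent control.

Step 6
Reactants: 13 methyl (3R,4E)-3-[(2R,3S)-2-hydroxy-3-methyl-4-oxohex-5-en-1-yl]-2-methylidenehex-4-enoate
Product: 14 methyl (3R,4E)-3-[(2R,3S)-2-[(tert-butyldimethylsilyl)oxy]-3-methyl-4-oxohex-5-en-1-yl]-2-methylidenehex-4-enoate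
Conditions: TBSOTf, 2,6-lutidine, CH2Cl2, −78 °C
Reagents that add atoms: tert-butyldimethylsilyl trifluoromethanesulfonate, CC(C)(C)[Si](C)(C)OS(=O)(=O)C(F)(F)F
Why: Silylation blocks the C-5 hydroxyl, which would otherwise add transannularly to C-8 or C-8a electrophiles and compete in the later acylation.

Step 7
Reactants: 14 methyl (3R,4E)-3-[(2R,3S)-2-[(tert-butyldimethylsilyl)oxy]-3-methyl-4-oxohex-5-en-1-yl]-2-methylidenehex-4-enoate
Product: 15 methyl 2-[(1R,5S,6R)-6-[(tert-butyldimethylsilyl)oxy]-5-methyl-4-oxocyclohept-2-en-1-yl]prop-2-enoate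
Conditions: second-generation Grubbs catalyst (5 mol%), CH2Cl2 (5 mM), 40 °C
Reagents that add atoms: none
Why: Ring-closing metathesis of the vinyl ketone with the propenyl group closes the cycloheptenone with loss of propene, while the 1,1-disubstituted acrylate alkene stays out of the reaction.

Step 8
Reactants: 16 (S)-but-3-yn-2-ol
Product: 17 tert-butyl{[(2S)-but-3-yn-2-yl]oxy}dimethylsilane
Conditions: TBSCl, imidazole, DMF, 23 °C
Reagents that add atoms: tert-butyldimethylsilyl chloride, CC(C)(C)[Si](C)(C)Cl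
Why: Standard silylation protects the chiral-pool carbinol that becomes the side-chain C-3′ stereocentre.

Step 9
Reactants: 15 methyl 2-[(1R,5S,6R)-6-[(tert-butyldimethylsilyl)oxy]-5-methyl-4-oxocyclohept-2-en-1-yl]prop-2-enoate; 17 tert-butyl{[(2S)-but-3-yn-2-yl]oxy}dimethylsilane
Product: 20 2-[(1R,5S,6R)-6-[(tert-butyldimethylsilyl)oxy]-4-{(3S)-3-[(tert-butyldimethylsilyl)oxy]but-1-yn-1-yl}-4-hydroxy-5-methylcyclohept-2-en-1-yl]prop-2-enoic acid (mixture of C-4 epimers), via lithium acetylide 18 (not isolated), via lithium alkoxide ester 19 (not isolated)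
Conditions: 17, n-BuLi, THF, −78 °C; 15, −78 °C; then LiOH, MeOH/H2O, 23 °C; HCl to pH 4
Reagents that add atoms: lithium hydroxide, [Li+].[OH-]
Why: 1,2-Addition of a lithium acetylide to the enone carbonyl (faster than attack on the acrylate ester at −78 °C) followed by saponification gives the carbinol acid; the configuration of the new carbinol does not matter.

Step 10
Reactants: 20 2-[(1R,5S,6R)-6-[(tert-butyldimethylsilyl)oxy]-4-{(3S)-3-[(tert-butyldimethylsilyl)oxy]but-1-yn-1-yl}-4-hydroxy-5-methylcyclohept-2-en-1-yl]prop-2-enoic acid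
Product: 21 (3aS,5R,6R,8aS)-5-[(tert-butyldimethylsilyl)oxy]-7-{(3S)-3-[(tert-butyldimethylsilyl)oxy]but-1-yn-1-yl}-6-methyl-3-methylidene-3,3a,4,5,6,8a-hexahydro-2H-cyclohepta[b]furan-2-one
Conditions: Re2O7 (3 mol%), CH2Cl2, 0 °C
Reagents that add atoms: none
Why: Proposed new method: Re2O7 converts either epimer of the tertiary vinyl alkynyl carbinol into its perrhenate ester, which undergoes [3,3] transposition/ionisation to an alkynyl-stabilised allyl cation whose C-8a terminus is captured 5-exo by the acrylic acid held on the α face of C-3a, axial attack next to the pseudo-equatorial tether allowing only the cis-fused γ-lactone and the new enyne conjugation driving the transposition; the closest known reactions are Re2O7-catalysed 1,3-transposition of allylic alcohols with trapping by pendant hydroxyl groups and the acid-mediated allylic rearrangement of vinyl ethynyl carbinols, neither shown with a carboxylic acid trap on such a substrate.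

Step 11
Reactants: 21 (3aS,5R,6R,8aS)-5-[(tert-butyldimethylsilyl)oxy]-7-{(3S)-3-[(tert-butyldimethylsilyl)oxy]but-1-yn-1-yl}-6-methyl-3-methylidene-3,3a,4,5,6,8a-hexahydro-2H-cyclohepta[b]furan-2-one
Product: 23 (3aS,5R,6S,7R,8S,8aR)-5-[(tert-butyldimethylsilyl)oxy]-7-{(3S)-3-[(tert-butyldimethylsilyl)oxy]but-1-yn-1-yl}-7,8-dihydroxy-6-methyl-3-methylideneoctahydro-2H-cyclohepta[b]furan-2-one, via epoxide 22 (not isolated)
Conditions: dimethyldioxirane, acetone, 0 °C; then H2O, HClO4 (5 mol%), THF, 0 °C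
Reagents that add atoms: dimethyldioxirane, CC1(C)OO1; water, O
Why: Epoxidation of the only electron-rich alkene occurs on the convex β face (anti to the allylic lactone oxygen at C-8a and the C-6 methyl), and acid-catalysed epoxide hydrolysis then opens at the tertiary propargylic C-7 with inversion, so C-8 keeps its β oxygen and C-7 receives an α hydroxyl (trans-diol).

Step 12
Reactants: 23 (3aS,5R,6S,7R,8S,8aR)-5-[(tert-butyldimethylsilyl)oxy]-7-{(3S)-3-[(tert-butyldimethylsilyl)oxy]but-1-yn-1-yl}-7,8-dihydroxy-6-methyl-3-methylideneoctahydro-2H-cyclohepta[b]furan-2-one; 24 (S)-2-methylbutanoic acid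
Product: 25 (3aS,5R,6S,7R,8S,8aR)-5-[(tert-butyldimethylsilyl)oxy]-7-{(3S)-3-[(tert-butyldimethylsilyl)oxy]but-1-yn-1-yl}-7-hydroxy-6-methyl-3-methylidene-2-oxooctahydro-2H-cyclohepta[b]furan-8-yl (2S)-2-methylbutanoate
Conditions: N,N'-diisopropylcarbodiimide, DMAP, CH2Cl2, 23 °C
Reagents that add atoms: none
Why: Steglich esterification acylates the only free secondary hydroxyl (C-8), the tertiary C-7 hydroxyl being inert, and the acid stereocentre is not enolised under these conditions.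

Step 13
Reactants: 25 (3aS,5R,6S,7R,8S,8aR)-5-[(tert-butyldimethylsilyl)oxy]-7-{(3S)-3-[(tert-butyldimethylsilyl)oxy]but-1-yn-1-yl}-7-hydroxy-6-methyl-3-methylidene-2-oxooctahydro-2H-cyclohepta[b]furan-8-yl (2S)-2-methylbutanoate
Product: 27 (3aS,5R,6S,7S,8S,8aR)-5-[(tert-butyldimethylsilyl)oxy]-7-{(3S)-3-[(tert-butyldimethylsilyl)oxy]butanoyl}-7-hydroxy-6-methyl-3-methylidene-2-oxooctahydro-2H-cyclohepta[b]furan-8-yl (2S)-2-methylbutanoate, via cyclic carbonate 26 (not isolated)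
Conditions: AgOAc (10 mol%), DBU (0.5 equiv), CO2 (1 atm), MeCN, 23 °C; then H2O, 40 °C
Reagents that add atoms: carbon dioxide, O=C=O; water, O
Why: CO2-relay hydration of a tertiary propargylic alcohol (AgOAc-catalysed carboxylative 5-exo-dig cyclisation to the α-alkylidene cyclic carbonate, then hydrolysis) places the ketone only on the alkyne carbon next to C-7, because the other propargylic oxygen is silylated.

Step 14
Reactants: 27 (3aS,5R,6S,7S,8S,8aR)-5-[(tert-butyldimethylsilyl)oxy]-7-{(3S)-3-[(tert-butyldimethylsilyl)oxy]butanoyl}-7-hydroxy-6-methyl-3-methylidene-2-oxooctahydro-2H-cyclohepta[b]furan-8-yl (2S)-2-methylbutanoate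
Product: 28 (3aS,5R,6S,7S,8S,8aR)-5,7-dihydroxy-7-[(3S)-3-hydroxybutanoyl]-6-methyl-3-methylidene-2-oxooctahydro-2H-cyclohepta[b]furan-8-yl (2S)-2-methylbutanoate
Conditions: HF·pyridine, THF, 0 → 23 °C
Reagents that add atoms: none
Why: Fluoride-mediated cleavage of both silyl ethers under mildly acidic conditions spares the β-hydroxy ketone, the α-ketol, the ester and the α-methylene lactone.

## Compound list

1 | (S)-but-3-en-2-ol | C[C@H](O)C=C | starting material
2 | 4,4-diethoxybut-1-ene | C=CCC(OCC)OCC | starting material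
3 | (2S,3E)-6,6-diethoxyhex-3-en-2-ol | C[C@H](O)/C=C/CC(OCC)OCC | intermediate
4 | prop-2-enoyl chloride | C=CC(=O)Cl | starting material
5 | (2S,3E)-6,6-diethoxyhex-3-en-2-yl prop-2-enoate | C[C@H](OC(=O)C=C)/C=C/CC(OCC)OCC | intermediate
6 | trimethylsilyl (3R,4E)-3-(2,2-diethoxyethyl)-2-methylidenehex-4-enoate | C=C(C(=O)O[Si](C)(C)C)[C@H](CC(OCC)OCC)/C=C/C | intermediate
7 | (3R,4E)-3-(2,2-diethoxyethyl)-2-methylidenehex-4-enoic acid | C=C(C(=O)O)[C@H](CC(OCC)OCC)/C=C/C | intermediate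
8 | methyl (3R,4E)-3-(2,2-diethoxyethyl)-2-methylidenehex-4-enoate | C=C(C(=O)OC)[C@H](CC(OCC)OCC)/C=C/C | intermediate
9 | methyl (3R,4E)-2-methylidene-3-(2-oxoethyl)hex-4-enoate | C=C(C(=O)OC)[C@H](CC=O)/C=C/C | intermediate
10 | pent-1-en-3-one | C=CC(=O)CC | starting material
11 | bis(isopinocampheyl)[(3Z)-penta-1,3-dien-3-yloxy]borane (isopinocampheyl groups from (+)-α-pinene) | C/C=C(/C=C)OB([C@@H]1C[C@@H]2C[C@H]([C@H]1C)C2(C)C)[C@@H]1C[C@@H]2C[C@H]([C@H]1C)C2(C)C | intermediate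
12 | O-bis(isopinocampheyl)boryl aldolate of 13 | C=C(C(=O)OC)[C@H](C[C@@H](OB([C@@H]1C[C@@H]2C[C@H]([C@H]1C)C2(C)C)[C@@H]1C[C@@H]2C[C@H]([C@H]1C)C2(C)C)[C@H](C)C(=O)C=C)/C=C/C | intermediate
13 | methyl (3R,4E)-3-[(2R,3S)-2-hydroxy-3-methyl-4-oxohex-5-en-1-yl]-2-methylidenehex-4-enoate | C=C(C(=O)OC)[C@H](C[C@@H](O)[C@H](C)C(=O)C=C)/C=C/C | intermediate
14 | methyl (3R,4E)-3-[(2R,3S)-2-[(tert-butyldimethylsilyl)oxy]-3-methyl-4-oxohex-5-en-1-yl]-2-methylidenehex-4-enoate | C=C(C(=O)OC)[C@H](C[C@@H](O[Si](C)(C)C(C)(C)C)[C@H](C)C(=O)C=C)/C=C/C | intermediate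
15 | methyl 2-[(1R,5S,6R)-6-[(tert-butyldimethylsilyl)oxy]-5-methyl-4-oxocyclohept-2-en-1-yl]prop-2-enoate | C=C(C(=O)OC)[C@@H]1C[C@@H](O[Si](C)(C)C(C)(C)C)[C@H](C)C(=O)C=C1 | intermediate
16 | (S)-but-3-yn-2-ol | C#C[C@H](C)O | starting material
17 | tert-butyl{[(2S)-but-3-yn-2-yl]oxy}dimethylsilane | C#C[C@H](C)O[Si](C)(C)C(C)(C)C | intermediate
18 | lithium acetylide of 17 | [Li]C#C[C@H](C)O[Si](C)(C)C(C)(C)C | intermediate
19 | lithium alkoxide of the methyl ester of 20 (carbinol centre unspecified, epimer mixture) | C=C(C(=O)OC)[C@@H]1C[C@@H](O[Si](C)(C)C(C)(C)C)[C@H](C)C(O[Li])(C#C[C@H](C)O[Si](C)(C)C(C)(C)C)C=C1 | intermediate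
20 | 2-[(1R,5S,6R)-6-[(tert-butyldimethylsilyl)oxy]-4-{(3S)-3-[(tert-butyldimethylsilyl)oxy]but-1-yn-1-yl}-4-hydroxy-5-methylcyclohept-2-en-1-yl]prop-2-enoic acid (C-4 epimer mixture, centre unspecified) | C=C(C(=O)O)[C@@H]1C[C@@H](O[Si](C)(C)C(C)(C)C)[C@H](C)C(O)(C#C[C@H](C)O[Si](C)(C)C(C)(C)C)C=C1 | intermediate
21 | (3aS,5R,6R,8aS)-5-[(tert-butyldimethylsilyl)oxy]-7-{(3S)-3-[(tert-butyldimethylsilyl)oxy]but-1-yn-1-yl}-6-methyl-3-methylidene-3,3a,4,5,6,8a-hexahydro-2H-cyclohepta[b]furan-2-one | C=C1C(=O)O[C@@H]2[C@H]1C[C@@H](O[Si](C)(C)C(C)(C)C)[C@H](C)C(C#C[C@H](C)O[Si](C)(C)C(C)(C)C)=C2 | intermediate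
22 | 7,8-epoxide of 21 with the oxirane oxygen on the β face, anti to the lactone ring (7S,8S) | C=C1C(=O)O[C@@H]2[C@H]1C[C@@H](O[Si](C)(C)C(C)(C)C)[C@H](C)[C@@]3(C#C[C@H](C)O[Si](C)(C)C(C)(C)C)O[C@@H]23 | intermediate
23 | (3aS,5R,6S,7R,8S,8aR)-5-[(tert-butyldimethylsilyl)oxy]-7-{(3S)-3-[(tert-butyldimethylsilyl)oxy]but-1-yn-1-yl}-7,8-dihydroxy-6-methyl-3-methylideneoctahydro-2H-cyclohepta[b]furan-2-one | C=C1C(=O)O[C@@H]2[C@H]1C[C@@H](O[Si](C)(C)C(C)(C)C)[C@H](C)[C@@](O)(C#C[C@H](C)O[Si](C)(C)C(C)(C)C)[C@H]2O | intermediate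
24 | (S)-2-methylbutanoic acid | CC[C@H](C)C(=O)O | starting material
25 | (3aS,5R,6S,7R,8S,8aR)-5-[(tert-butyldimethylsilyl)oxy]-7-{(3S)-3-[(tert-butyldimethylsilyl)oxy]but-1-yn-1-yl}-7-hydroxy-6-methyl-3-methylidene-2-oxooctahydro-2H-cyclohepta[b]furan-8-yl (2S)-2-methylbutanoate | C=C1C(=O)O[C@@H]2[C@H]1C[C@@H](O[Si](C)(C)C(C)(C)C)[C@H](C)[C@@](O)(C#C[C@H](C)O[Si](C)(C)C(C)(C)C)[C@H]2OC(=O)[C@@H](C)CC | intermediate
26 | spiro (Z)-α-alkylidene cyclic carbonate of 25 (1,3-dioxolan-2-one joining O-7 and the alkyne carbon next to C-7) | C=C1C(=O)O[C@@H]2[C@H]1C[C@@H](O[Si](C)(C)C(C)(C)C)[C@H](C)[C@]3(OC(=O)O/C3=C\[C@H](C)O[Si](C)(C)C(C)(C)C)[C@H]2OC(=O)[C@@H](C)CC | intermediate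
27 | (3aS,5R,6S,7S,8S,8aR)-5-[(tert-butyldimethylsilyl)oxy]-7-{(3S)-3-[(tert-butyldimethylsilyl)oxy]butanoyl}-7-hydroxy-6-methyl-3-methylidene-2-oxooctahydro-2H-cyclohepta[b]furan-8-yl (2S)-2-methylbutanoate | C=C1C(=O)O[C@@H]2[C@H]1C[C@@H](O[Si](C)(C)C(C)(C)C)[C@H](C)[C@@](O)(C(=O)C[C@H](C)O[Si](C)(C)C(C)(C)C)[C@H]2OC(=O)[C@@H](C)CC | intermediate
28 | (3aS,5R,6S,7S,8S,8aR)-5,7-dihydroxy-7-[(3S)-3-hydroxybutanoyl]-6-methyl-3-methylidene-2-oxooctahydro-2H-cyclohepta[b]furan-8-yl (2S)-2-methylbutanoate | C=C1C(=O)O[C@@H]2[C@H]1C[C@@H](O)[C@H](C)[C@@](O)(C(=O)C[C@H](C)O)[C@H]2OC(=O)[C@@H](C)CC | target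

## Step count and risks

Total steps: 14. Longest linear sequence: 13 (steps 1–7 and 9–14; step 8 is a one-step side branch).

**Step 10 (the new transpositive lactonisation).** It may fail through Meyer–Schuster rearrangement, loss of a silyl ether, or erosion of the cis ring fusion if the lactone re-ionises. The fallback uses known reactions and sets out from 20. Dauben-type oxidative 1,3-transposition with pyridinium chlorochromate ([C5H5NH][CrO3Cl]) in CH2Cl2 gives the transposed ynenone acid 2-[(1S,5R,6R)-6-[(tert-butyldimethylsilyl)oxy]-4-{(3S)-3-[(tert-butyldimethylsilyl)oxy]but-1-yn-1-yl}-5-methyl-2-oxocyclohept-3-en-1-yl]prop-2-enoic acid F1. Luche reduction (NaBH4, CeCl3·7H2O, MeOH, −40 °C), with hydride arriving anti to the neighbouring acrylic acid substituent, gives the cis-hydroxy acid 2-[(1S,2S,5R,6R)-6-[(tert-butyldimethylsilyl)oxy]-4-{(3S)-3-[(tert-butyldimethylsilyl)oxy]but-1-yn-1-yl}-2-hydroxy-5-methylcyclohept-3-en-1-yl]prop-2-enoic acid F2. Camphorsulfonic acid (cat.) in CH2Cl2 closes it to the lactone, and the path comes back to the route at 21.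

**Step 5 (boron aldol of a vinyl ketone).** Enolisation of pent-1-en-3-one with an amine and a boron triflate may polymerise the enone, and the level of induction is not certain; the sense of induction assigned to (−)-Ipc2BOTf is taken from memory and should be checked before use. The fallback sets out from 9 and uses an auxiliary instead of a chiral boron reagent. Evans syn-aldol reaction with (4S)-4-benzyl-3-propanoyl-1,3-oxazolidin-2-one (Bu2BOTf, iPr2NEt, CH2Cl2, −78 → 0 °C) gives the imide methyl (3R,4E)-3-[(2R,3S)-4-[(4S)-4-benzyl-2-oxo-1,3-oxazolidin-3-yl]-2-hydroxy-3-methyl-4-oxobutyl]-2-methylidenehex-4-enoate F3. Transamidation (MeNHOMe·HCl, AlMe3, CH2Cl2, 0 °C) gives the Weinreb amide methyl (3R,4E)-3-[(2R,3S)-2-hydroxy-4-[methoxy(methyl)amino]-3-methyl-4-oxobutyl]-2-methylidenehex-4-enoate F4. Silylation (TBSOTf, 2,6-lutidine) gives methyl (3R,4E)-3-[(2R,3S)-2-[(tert-butyldimethylsilyl)oxy]-4-[methoxy(methyl)amino]-3-methyl-4-oxobutyl]-2-methylidenehex-4-enoate F5. Vinylmagnesium bromide (THF, −78 → 0 °C) converts it into the vinyl ketone, and the path comes back to the route at 14.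

**Step 13 (late-stage hydration next to base-sensitive groups).** DBU and water may attack the α-methylene lactone or eliminate the β-silyloxy ketone product, and the internal alkyne may cyclise slowly. The fallback sets out from 25 and hydrates the alkyne without base or CO2, by π-acid catalysis with anchimeric assistance. Ph3PAuNTf2 (2 mol%) in wet 1,4-dioxane at 23 °C lets the C-8 ester carbonyl add 6-exo-dig to the activated alkyne at the carbon next to C-7. Hydrolysis of the resulting dioxanylium ion returns the ester and gives the ketone directly, so the path comes back to the route at 27; new compounds on its way: none F0.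

Further compounds
F1 | step 10 | 2-[(1S,5R,6R)-6-[(tert-butyldimethylsilyl)oxy]-4-{(3S)-3-[(tert-butyldimethylsilyl)oxy]but-1-yn-1-yl}-5-methyl-2-oxocyclohept-3-en-1-yl]prop-2-enoic acid | C=C(C(=O)O)[C@@H]1C[C@@H](O[Si](C)(C)C(C)(C)C)[C@H](C)C(C#C[C@H](C)O[Si](C)(C)C(C)(C)C)=CC1=O
F2 | step 10 | 2-[(1S,2S,5R,6R)-6-[(tert-butyldimethylsilyl)oxy]-4-{(3S)-3-[(tert-butyldimethylsilyl)oxy]but-1-yn-1-yl}-2-hydroxy-5-methylcyclohept-3-en-1-yl]prop-2-enoic acid | C=C(C(=O)O)[C@@H]1C[C@@H](O[Si](C)(C)C(C)(C)C)[C@H](C)C(C#C[C@H](C)O[Si](C)(C)C(C)(C)C)=C[C@@H]1O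
F3 | step 5 | methyl (3R,4E)-3-[(2R,3S)-4-[(4S)-4-benzyl-2-oxo-1,3-oxazolidin-3-yl]-2-hydroxy-3-methyl-4-oxobutyl]-2-methylidenehex-4-enoate | C=C(C(=O)OC)[C@H](C[C@@H](O)[C@H](C)C(=O)N1[C@@H](Cc2ccccc2)COC1=O)/C=C/C
F4 | step 5 | methyl (3R,4E)-3-[(2R,3S)-2-hydroxy-4-[methoxy(methyl)amino]-3-methyl-4-oxobutyl]-2-methylidenehex-4-enoate | C=C(C(=O)OC)[C@H](C[C@@H](O)[C@H](C)C(=O)N(C)OC)/C=C/C
F5 | step 5 | methyl (3R,4E)-3-[(2R,3S)-2-[(tert-butyldimethylsilyl)oxy]-4-[methoxy(methyl)amino]-3-methyl-4-oxobutyl]-2-methylidenehex-4-enoate | C=C(C(=O)OC)[C@H](C[C@@H](O[Si](C)(C)C(C)(C)C)[C@H](C)C(=O)N(C)OC)/C=C/C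
F0 | step 13 | none | none
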